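My unit is the J that one D costs: one to make G and Z, and a second if Z binds as X.

| flask | D | J | remark | time |
|---|---|---|---|---|
| north-west | 0.10 M | 0.169 M | run made earlier |  |
| spring | 0.025 M | 0.169 M |  | 30 min |
| summer | 0.094 M | 0.169 M |  | 30 min |
| autumn | 0.025 M | 0.600 M |  | 30 min |
| winter | 0.030 M | 0.0600 M |  | 30 min |
- north-west (time / min: G / %): 1.50: 42.2; 5.00: 66.6; 8.00: 73.8; 12.0: 77.6; 20.0: 81.8

(readings scatter by 0.3 percentage points)
- the flasks put in order of amount of G, in percent of the D charged, best first, at 30 min (spring / summer / autumn / winter)
- the same order at 1.5 min (spring / summer / autumn / winter)
- the amount of G, in percent of the D charged of the flask you put first, at 30 min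
- the amount of G, in percent of the D charged of the flask you put last, at 30 min

On that count, with every Z bound, the J of the north-west flask pays for 84.5 % of its D, and its readings reach 81.8 % by 20.0 min, just below this.

For autumn, 0.550 M is what I call spare J, the J charged less two per D charged. Two extreme flasks can be solved in the head. If J is short, it is the limiting reagent, and with every Z bound its charge pays for a share of the D equal to J charged over two D charged, which for summer is 89.9 %; I take that as a mark near which G slows, not as a stop. If J is plentiful, D goes quickly and G then sits in the spare J, decaying by J + G → Q in a pseudo-first-order way, at a rate proportional to spare J.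

Real flasks lie between: G climbs, then sags by as much as their spare J allows. Summer has none, and winter charges exactly two J per D. Spring has 0.119 M, so I expect autumn's G to sink 4.62 times as fast as spring's. The north-west run has no spare J, and its readings show no fall, so they give me no constant for the decay. I commit to the direction only: autumn last.

The forecast says spring > summer > winter > autumn at 30 min and autumn > spring > summer > winter at 1.5 min, with 95 % (89 % to 99 %) for spring and 82 % (68 % to 87 %) for autumn. Its ground for the curve: “G never falls, so loss of G to Q is not the cause”.

The flasks give summer > winter > spring > autumn at 30 min: summer 86.4 %, winter 82.7 %, spring 74.5 %, autumn 24.0 %. The early order is autumn > spring > summer > winter, as forecast.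

    J + G → Q (k = 0.00150 M⁻¹ s⁻¹)
    J + Z ⇌ X, settled at all times (K = 738 M⁻¹)
    D + J → Z + G (k = 0.0516 M⁻¹ s⁻¹)

In autumn, half of the making of G is done by 0.382 min, but half of its loss only by 10.3 min. So G spends nearly all of the 30 min exposed to J, and the spare J counts its lifetimes: 1.48, leaving 22.7 %. The autumn charge read at 8.0 min has the same spare J, so the count is 0.396 lifetimes, leaving 67.3 % of G. That flask gives 69.3 %.

The readings are calculated with made-up constants; scatter was added.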